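Assumption: atoms carry germacrane numbers (ring C1–C10, lactone carbons C11–C13, C14 on C10, C15 on C4), and compounds 23–25 are taken as mixtures of epimers at the C7 carbinol, a centre that step 16 removes. TBS = tert-butyldimethylsilyl, PMB = 4-methoxybenzyl.

## The problem

Target 31 is a heliangolide-type germacranolide: a ten-membered carbocycle (C1–C10) trans-fused across C6–C7 to an α-methylene-γ-butyrolactone (C11–C13). It carries a Z-trisubstituted C4=C5 alkene, a trans 1,10-epoxide, an acetate at C3 and an isovalerate at C8. Six stereocentres have to be set (1R,3S,6R,7R,8S,10R). C3 and C8 are isolated carbinol centres that no neighbour can control, so they are best bought from the chiral pool. C6 and C7 are contiguous with C8 and can be set relative to it, and C1/C10 can only come from face-selective oxidation of an E alkene held in the ring. The ten-membered ring is strained, so the closing bond should be one whose formation also delivers the lactone. The sensitive groups fix the order of events: the α-methylene lactone is a Michael acceptor and can relactonise to O8 under base, the two different esters can migrate, and the epoxide can open transannularly onto C4=C5 under acid, so it must come last. The enabling feature is the E C1=C10 alkene: it bears the C14 methyl and is homoallylic to both the C3 and the C8 oxygen. That is the pattern left when methyl and a metal add syn across a terminal C1≡C10 alkyne and the alkenylmetal then opens a C2–C3 epoxide.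

## Retrosynthesis

**Epoxide (C1–O, C10–O).** The epoxide of 31 is removed first, giving triene 30. Only in the ring are the two faces of C1=C10 different, and the epoxide would not survive the acidic and Lewis-acidic steps before it. The forward step needs a peracid that picks the most electron-rich alkene and the outward face of the ring.

**C8 ester (O8–acyl).** The isovalerate of 30 is cut to alcohol 29 and this to silyl ether 28. O8 has to stay blocked while the lactone forms, otherwise the 8,12-olide competes. The C3 acetate is placed earlier, which spares a second late deprotection. The forward steps need a fluoride source that leaves lactone and acetate alone, then a mild acylation.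

**Ring closure (C6–C7 and O6–C12).** 28 is opened to the acyclic bromo enal 26. An allylchromium addition through C7 onto the C6 aldehyde forms the ring bond, the exocyclic C11=C13 alkene and, after lactonisation, the lactone in one operation. Cutting C7–C8 instead would make the C8 centre in the ring-closing event rather than buying it. Closing at either alkene would leave the alkene geometry to chance in a ten-membered ring. The precursor has only two stereocentres (C3, C8), and the forward reaction must set C6 and C7 from C8 and the ring.

**Allyl bromide (C7–C11).** 26 goes back through hydroxy enal 25, diol 24 and Morita–Baylis–Hillman adduct 23 to aldehyde 21 and methyl acrylate 22. The C11–C13 unit arrives as a bulk chemical, and the allylic transposition to the bromide gives the Z-bromomethyl enoate by thermodynamic preference. Aldehyde 21 comes from PMB ether 19 through alcohol 20. This asks for an amine-catalysed addition that does not epimerise C8.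

**Z alkene (C4=C5, with O3–C6 tied temporarily).** The Z geometry of 19 is traced through diol 17 to butenolide 16, whose ring can only hold the Z alkene. 16 comes from acyloin 13 and ketenylidene ylide 14 by O-acylation and intramolecular Wittig reaction. An intermolecular olefination of the ketone would have to win Z selectivity against the intrinsic bias. Here the C3 oxygen, which is needed anyway, enforces it. Opening 16 by reduction gives a diol whose primary and secondary hydroxyls are easily told apart, so the C3 acetate is placed at this point (17 to 19). 13 is the hydrolysed form of ketal 12.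

**Key disconnection (C1–C2 and C10–C14).** 12 is cut into alkyne 5, epoxide 8 and trimethylaluminium 9. One operation makes both bonds, fixes the E geometry through syn addition, and leaves the C3 hydroxyl free and distinct from the protected C8 oxygen. A Wittig or Julia route to the same trisubstituted alkene would need a methyl ketone and would give mixtures. The fragments are of similar size and each holds one stereocentre. The forward reaction needs methyl on the internal alkyne carbon and attack at the CH2 end of the epoxide.

**Fragments.** Alkyne 5 comes from alkynol 4, made by opening PMB glycidyl ether 2 (from (R)-glycidol 1) with lithium acetylide 3. Epoxide 8 comes from racemic epoxide 7 by hydrolytic kinetic resolution, and 7 from vinyl dioxolane 6. Both sequences use stock reactions and move no stereocentre.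

## Roads not taken

**Alternative 1:** The ring is cut at C7–C8. In the forward direction CrCl2 or indium turns the bromomethyl butenolide A1, which carries the aldehyde at C8, into an allylmetal that attacks through C7. The alkene moves to C11=C13 and hydroxy lactone A2 results, the same compound as 29 of the chosen route.
- Merits: C6 is fixed in the lactone before the ring closes, and the C8 hydroxyl arrives free, which saves the silylation and desilylation that the chosen plan spends on O8. In these respects it is the better road.
- Weak points: C7 and C8 are both created in the macrocyclisation, so the C8 configuration depends on ring conformation. The aldehyde of A1 is β,γ-unsaturated toward C10=C1 and prone to slip into conjugation. A1 still needs its own stereoselective route to the E C1=C10 alkene and to C6.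
- Comparison: the chosen plan buys C8 with certainty from glycidol, uses it to steer C7, and builds C1=C10 in the same operation that joins the halves. It also has two centres (C6, C7) set in its ring closure.

**Alternative 2:** The C1–C4 and C5–C10 bonds of the bicyclo[2.2.0]hexane core of photoadduct A3 are cleaved by flash thermolysis to give the E,Z-cyclodecadienone A4.
- Merits: no macrocyclisation is needed, both ring alkenes arise in one step, and the ring is reached in fewer steps than in the chosen plan.
- Weak points: A4 lacks the C3 oxygen and all three lactone carbons. Adding them needs an allylic oxidation that must choose C3 among five allylic positions, an alkylation at C7 next to a ketone that can also enolise toward C5, and a face-selective reduction at C6. A 1,5-diene in a ten-membered ring is liable to Cope rearrangement at thermolysis temperatures. Only the C8 centre carries absolute configuration.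
- Comparison: the shorter ring synthesis is paid for by late oxygenation of uncertain selectivity. The chosen plan places every oxygen before the ring closes.

**Alternative 3:** The ring is cut at C1–C10. SmI2 (or low-valent titanium) reduces the C1 aldehyde and C10 methyl ketone of keto aldehyde A5 to ketyls that couple to the 1,10-diol A6.
- Merits: the lactone with C6 and C7 is made before the ring, in a small-ring setting. The epoxide would come from the diol by sulfonylation at C1 and displacement by O10, so its configuration would not depend on the face selectivity of a peracid. In this respect it is better than the chosen plan.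
- Weak points: the coupling must give the one diol diastereomer of four that has the right C10 centre and the inverted C1 centre, in a ten-membered ring where pinacol closures are hard to steer. The ketyl at C10 is β to the C8 silyloxy group and can eliminate it. The lactone lacks C13, so a methylenation and extra protecting-group steps follow.
- Comparison: the chosen plan sets the E geometry, and with it the trans epoxide, in an intermolecular step that cannot give the other isomer. Against it stands one face-selective epoxidation on a ring whose outward face is predictable.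

Key step: step 6

## Route

Step 1
Reactants: 1 (R)-glycidol
Product: 2 (S)-2-[(4-methoxybenzyloxy)methyl]oxirane
Conditions: NaH, 4-methoxybenzyl chloride, Bu4NI (cat.), DMF, 0 °C to rt
Reagents that add atoms: 4-methoxybenzyl chloride, COc1ccc(CCl)cc1
Why: Williamson etherification of the primary alkoxide; the stereocentre is not a reacting centre, and the Payne rearrangement of the glycidol alkoxide is degenerate and returns the same enantiomer.

Step 2
Reactants: 2 (S)-2-[(4-methoxybenzyloxy)methyl]oxirane; 3 lithium acetylide–ethylenediamine complex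
Product: 4 (S)-1-(4-methoxybenzyloxy)pent-4-yn-2-ol
Conditions: LiC≡CH·H2NCH2CH2NH2, DMSO, 10 °C to rt
Reagents that add atoms: none
Why: SN2 opening of the terminal epoxide at its CH2 carbon by the acetylide gives the homopropargylic alcohol directly as the terminal alkyne; C8 keeps its configuration because it is not attacked.

Step 3
Reactants: 4 (S)-1-(4-methoxybenzyloxy)pent-4-yn-2-ol
Product: 5 (S)-tert-butyl{[1-(4-methoxybenzyloxy)pent-4-yn-2-yl]oxy}dimethylsilane
Conditions: TBSCl, imidazole, DMF, rt
Reagents that add atoms: tert-butyldimethylsilyl chloride, CC(C)(C)[Si](C)(C)Cl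
Why: Standard silylation of a secondary alcohol; the silyl ether keeps O8 apart from the hydroxyl that the key step will create at C3 and is inert to organoaluminium reagents.

Step 4
Reactants: 6 2-methyl-2-vinyl-1,3-dioxolane
Product: 7 rac-2-methyl-2-(oxiran-2-yl)-1,3-dioxolane
Conditions: mCPBA, NaHCO3, CH2Cl2, reflux
Reagents that add atoms: 3-chloroperbenzoic acid, O=C(OO)c1cccc(Cl)c1
Why: Prilezhaev epoxidation; the alkene is deactivated by the ketal and needs forcing conditions, and the bicarbonate buffer protects the ketal from the acid formed.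

Step 5
Reactants: 7 rac-2-methyl-2-(oxiran-2-yl)-1,3-dioxolane
Product: 8 2-methyl-2-[(S)-oxiran-2-yl]-1,3-dioxolane
Conditions: (R,R)-(salen)Co(OAc) (0.5 mol%; salen = N,N′-bis(3,5-di-tert-butylsalicylidene)-1,2-cyclohexanediamine dianion), H2O (0.55 equiv), THF, 0 °C to rt; distillation
Reagents that add atoms: none
Why: Jacobsen hydrolytic kinetic resolution with the trivalent cobalt salen acetate; the (R,R) catalyst hydrates the (R)-epoxide and should leave the (S)-epoxide, the same spatial sense in which it leaves (S)-epichlorohydrin and (S)-methyl glycidate. Bulky α-branched terminal epoxides are within the known scope.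

Step 6
Reactants: 5 (S)-tert-butyl{[1-(4-methoxybenzyloxy)pent-4-yn-2-yl]oxy}dimethylsilane; 9 trimethylaluminium; 8 2-methyl-2-[(S)-oxiran-2-yl]-1,3-dioxolane
Product: 12 (1S,3E,6S)-6-(tert-butyldimethylsilyloxy)-7-(4-methoxybenzyloxy)-4-methyl-1-(2-methyl-1,3-dioxolan-2-yl)hept-3-en-1-ol, via alkenyldimethylalane 10 (not isolated), via lithium alkenylalanate 11 (not isolated)
Conditions: AlMe3 (3 equiv), Cp2ZrCl2 (0.25 equiv), CH2Cl2, 0 °C to rt; volatiles removed in vacuo; hexane, n-BuLi, 0 °C; then 8, THF, 0 °C to rt
Reagents that add atoms: none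
Why: Cp2ZrCl2 and AlMe3 form a methylzirconium–aluminate pair that adds methyl and metal syn across the terminal alkyne of 5, methyl to the internal carbon C10 (C10–C14 bond) and metal to C1, and transmetalation gives the (E)-alkenylalane 10. n-BuLi turns 10 into alanate 11, which transfers its alkenyl group, in preference to butyl or methyl, to the CH2 carbon C2 of epoxide 8 in an SN2 opening (C1–C2 bond) with retention of alkene geometry. The closest known reaction type is the zirconium-catalysed methylalumination of terminal alkynes followed by alkenylalanate opening of monosubstituted epoxides. No ring is closed and no stereocentre is created: C8 comes in with 5 and C3 with 8, and C3 keeps its configuration because the attack is at C2. The step needs three selectivities. Methyl on the internal carbon and the E geometry are inherent to the syn carbometalation of a terminal alkyne, and the homopropargylic silyl ether is not known to override them. Attack at C2 is secured because the other epoxide carbon is shielded by the quaternary ketal carbon, and because the epoxide is not allylic no SN2′ path exists. The silyl ether, the PMB ether and the dioxolane are not attacked by the alane, provided excess AlMe3 is stripped before the ate complex is made.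

Step 7
Reactants: 12 (1S,3E,6S)-6-(tert-butyldimethylsilyloxy)-7-(4-methoxybenzyloxy)-4-methyl-1-(2-methyl-1,3-dioxolan-2-yl)hept-3-en-1-ol
Product: 13 (3S,5E,8S)-8-(tert-butyldimethylsilyloxy)-3-hydroxy-9-(4-methoxybenzyloxy)-6-methylnon-5-en-2-one
Conditions: PPTS (cat.), acetone/H2O 10:1, 50 °C
Reagents that add atoms: water, O
Why: Mild acid hydrolysis of the dioxolane; a secondary TBS ether and a PMB ether are stable to pyridinium tosylate, and the acyloin is used at once to limit enolisation at C3.

Step 8
Reactants: 13 (3S,5E,8S)-8-(tert-butyldimethylsilyloxy)-3-hydroxy-9-(4-methoxybenzyloxy)-6-methylnon-5-en-2-one; 14 ketenylidenetriphenylphosphorane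
Product: 16 (S)-5-[(2E,5S)-5-(tert-butyldimethylsilyloxy)-6-(4-methoxybenzyloxy)-3-methylhex-2-en-1-yl]-4-methylfuran-2(5H)-one, via phosphoranylidene acetate 15 (not isolated)
Conditions: Ph3P=C=C=O, toluene, 90 °C
Reagents that add atoms: none
Why: The C3 hydroxyl adds to the ketene ylide to give the ester ylide 15, which closes onto the C4 ketone by intramolecular Wittig reaction, the known route from α-hydroxy ketones to butenolides. The five-membered ring can only contain the Z alkene, so C3 and C6 end up cis across C4=C5.

Step 9
Reactants: 16 (S)-5-[(2E,5S)-5-(tert-butyldimethylsilyloxy)-6-(4-methoxybenzyloxy)-3-methylhex-2-en-1-yl]-4-methylfuran-2(5H)-one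
Product: 17 (2Z,4S,6E,9S)-9-(tert-butyldimethylsilyloxy)-10-(4-methoxybenzyloxy)-3,7-dimethyldeca-2,6-diene-1,4-diol
Conditions: i-Bu2AlH (4 equiv), CH2Cl2, −78 to 0 °C; aq. potassium sodium tartrate
Reagents that add atoms: none
Why: 1,2-Reduction of the butenolide through the lactol to the Z-configured ene-1,4-diol; excess hydride carries the lactol on so that it cannot dehydrate to a furan on work-up.

Step 10
Reactants: 17 (2Z,4S,6E,9S)-9-(tert-butyldimethylsilyloxy)-10-(4-methoxybenzyloxy)-3,7-dimethyldeca-2,6-diene-1,4-diol
Product: 19 (2Z,4S,6E,9S)-1,9-bis(tert-butyldimethylsilyloxy)-10-(4-methoxybenzyloxy)-3,7-dimethyldeca-2,6-dien-4-yl acetate, via mono-silyl ether 18 (not isolated)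
Conditions: TBSCl (1.05 equiv), imidazole, CH2Cl2, −20 to 0 °C; then Ac2O, Et3N, DMAP (cat.), rt
Reagents that add atoms: tert-butyldimethylsilyl chloride, CC(C)(C)[Si](C)(C)Cl; acetic anhydride, CC(=O)OC(C)=O
Why: The primary allylic hydroxyl at C6 is silylated much faster than the hindered secondary one at C3, which is then acetylated in the same flask; this installs the C3 acetate of the target.

Step 11
Reactants: 19 (2Z,4S,6E,9S)-1,9-bis(tert-butyldimethylsilyloxy)-10-(4-methoxybenzyloxy)-3,7-dimethyldeca-2,6-dien-4-yl acetate
Product: 20 (2Z,4S,6E,9S)-1,9-bis(tert-butyldimethylsilyloxy)-10-hydroxy-3,7-dimethyldeca-2,6-dien-4-yl acetate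
Conditions: DDQ, CH2Cl2/pH 7 phosphate buffer, 0 °C
Reagents that add atoms: none
Why: Oxidative cleavage of the PMB ether through its benzylic cation; acetate, silyl ethers and trisubstituted alkenes are stable under buffered conditions.

Step 12
Reactants: 20 (2Z,4S,6E,9S)-1,9-bis(tert-butyldimethylsilyloxy)-10-hydroxy-3,7-dimethyldeca-2,6-dien-4-yl acetate
Product: 21 (2Z,4S,6E,9S)-1,9-bis(tert-butyldimethylsilyloxy)-3,7-dimethyl-10-oxodeca-2,6-dien-4-yl acetate
Conditions: Dess–Martin periodinane, NaHCO3, CH2Cl2, 0 °C to rt
Reagents that add atoms: none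
Why: Neutral oxidation of the primary alcohol to the α-silyloxy aldehyde without epimerising C8; the aldehyde is used crude.

Step 13
Reactants: 21 (2Z,4S,6E,9S)-1,9-bis(tert-butyldimethylsilyloxy)-3,7-dimethyl-10-oxodeca-2,6-dien-4-yl acetate; 22 methyl acrylate
Product: 23 methyl (4S,6E,9S,10Z)-9-acetoxy-4,12-bis(tert-butyldimethylsilyloxy)-3-hydroxy-6,10-dimethyl-2-methylidenedodeca-6,10-dienoate (both C3 carbinol epimers of this name, i.e. C7 in germacrane numbering)
Conditions: methyl acrylate (neat, excess), DABCO (1 equiv), rt
Reagents that add atoms: none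
Why: Morita–Baylis–Hillman reaction; α-alkoxy aldehydes are activated acceptors, and the configuration of the new carbinol does not matter because step 16 removes it.

Step 14
Reactants: 23 methyl (4S,6E,9S,10Z)-9-acetoxy-4,12-bis(tert-butyldimethylsilyloxy)-3-hydroxy-6,10-dimethyl-2-methylidenedodeca-6,10-dienoate
Product: 24 methyl (4S,6E,9S,10Z)-9-acetoxy-4-(tert-butyldimethylsilyloxy)-3,12-dihydroxy-6,10-dimethyl-2-methylidenedodeca-6,10-dienoate
Conditions: HF·pyridine, pyridine, THF, 0 °C
Reagents that add atoms: none
Why: Buffered HF·pyridine removes a primary allylic TBS ether much faster than the secondary one at C8; the short reaction at 0 °C limits acetyl migration from O3 to O6.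

Step 15
Reactants: 24 methyl (4S,6E,9S,10Z)-9-acetoxy-4-(tert-butyldimethylsilyloxy)-3,12-dihydroxy-6,10-dimethyl-2-methylidenedodeca-6,10-dienoate
Product: 25 methyl (4S,6E,9S,10Z)-9-acetoxy-4-(tert-butyldimethylsilyloxy)-3-hydroxy-6,10-dimethyl-2-methylidene-12-oxododeca-6,10-dienoate
Conditions: TEMPO (cat.), PhI(OAc)2, CH2Cl2, rt
Reagents that add atoms: none
Why: Oxoammonium oxidation selects the primary allylic alcohol over the secondary, electron-poor Morita–Baylis–Hillman carbinol and is known to keep Z-allylic alcohols Z on the way to the enal.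

Step 16
Reactants: 25 methyl (4S,6E,9S,10Z)-9-acetoxy-4-(tert-butyldimethylsilyloxy)-3-hydroxy-6,10-dimethyl-2-methylidene-12-oxododeca-6,10-dienoate
Product: 26 methyl (2Z,4S,6E,9S,10Z)-9-acetoxy-2-(bromomethyl)-4-(tert-butyldimethylsilyloxy)-6,10-dimethyl-12-oxododeca-2,6,10-trienoate
Conditions: NBS, Me2S, CH2Cl2, −20 to 0 °C
Reagents that add atoms: N-bromosuccinimide, O=C1CCC(=O)N1Br
Why: Corey–Kim-type activation of the carbinol as an alkoxysulfonium ion and SN2′ attack of bromide at the methylidene carbon is the standard conversion of Morita–Baylis–Hillman adducts into (Z)-2-(bromomethyl)alk-2-enoates; the aldehyde is inert to the reagent.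

Step 17
Reactants: 26 methyl (2Z,4S,6E,9S,10Z)-9-acetoxy-2-(bromomethyl)-4-(tert-butyldimethylsilyloxy)-6,10-dimethyl-12-oxododeca-2,6,10-trienoate
Product: 28 (3S,6R,7S,8S)-3-acetoxy-8-(tert-butyldimethylsilyloxy)germacra-1(10)E,4Z,11(13)-trien-6,12-olide, via carbocyclic hydroxy ester 27 (not isolated)
Conditions: CrCl2 (10 equiv), DMF, slow addition of 26 to 0.003 M, rt
Reagents that add atoms: none
Why: Intramolecular Nozaki–Hiyama–Kishi-type allylation, a known closure for ten-membered germacranolide rings: divalent chromium turns the allylic bromide into an allylchromium species that adds through C7 to the C6 aldehyde in a chair transition state, and the chromium alkoxide of 27 lactonises onto the methyl ester. The anti C6/C7 relationship (trans lactone) is expected from the equilibrating allylchromium reacting with C5 and C8 both equatorial. C7 should be set relative to C8 by attack on the allyl face opposite the silyloxy group, with H8 in the allyl plane to avoid allylic 1,3-strain and the C9 tether on the attacked face.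

Step 18
Reactants: 28 (3S,6R,7S,8S)-3-acetoxy-8-(tert-butyldimethylsilyloxy)germacra-1(10)E,4Z,11(13)-trien-6,12-olide
Product: 29 (3S,6R,7R,8S)-3-acetoxy-8-hydroxygermacra-1(10)E,4Z,11(13)-trien-6,12-olide
Conditions: HF·pyridine, THF, 0 °C to rt
Reagents that add atoms: none
Why: Acidic fluoride cleaves the secondary TBS ether without the basic conditions that would promote relactonisation to O8, acetate migration or conjugate addition to the methylene lactone (the C7 descriptor changes only because silicon leaves O8).

Step 19
Reactants: 29 (3S,6R,7R,8S)-3-acetoxy-8-hydroxygermacra-1(10)E,4Z,11(13)-trien-6,12-olide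
Product: 30 (3S,6R,7R,8S)-3-acetoxy-8-(3-methylbutanoyloxy)germacra-1(10)E,4Z,11(13)-trien-6,12-olide
Conditions: (Me2CHCH2CO)2O, Et3N, DMAP (cat.), CH2Cl2, 0 °C to rt
Reagents that add atoms: 3-methylbutanoic anhydride, CC(C)CC(=O)OC(=O)CC(C)C
Why: DMAP-catalysed acylation of the only free hydroxyl; acylation is expected to outrun relactonisation under these mild conditions.

Step 20
Reactants: 30 (3S,6R,7R,8S)-3-acetoxy-8-(3-methylbutanoyloxy)germacra-1(10)E,4Z,11(13)-trien-6,12-olide
Product: 31 (1R,3S,6R,7R,8S,10R)-3-acetoxy-1,10-epoxy-8-(3-methylbutanoyloxy)germacra-4Z,11(13)-dien-6,12-olide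
Conditions: mCPBA, NaHCO3, CH2Cl2, 0 °C
Reagents that add atoms: 3-chloroperbenzoic acid, O=C(OO)c1cccc(Cl)c1
Why: Prilezhaev epoxidation of the only electron-rich alkene; C4=C5 is deactivated by two allylic acyloxy groups and C11=C13 by conjugation. Stereospecific syn addition to the E alkene gives the trans epoxide, and attack on the outward face of C1=C10 in the ring conformer is expected to give the (1R,10R) isomer; the buffer prevents acid-induced transannular opening.

## Compound list

1 | (R)-glycidol | OC[C@@H]1CO1 | starting material
2 | (S)-2-[(4-methoxybenzyloxy)methyl]oxirane | COc1ccc(COC[C@@H]2CO2)cc1 | intermediate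
3 | lithium acetylide–ethylenediamine complex | [Li]C#C.NCCN | starting material
4 | (S)-1-(4-methoxybenzyloxy)pent-4-yn-2-ol | C#CC[C@H](O)COCc1ccc(OC)cc1 | intermediate
5 | (S)-tert-butyl{[1-(4-methoxybenzyloxy)pent-4-yn-2-yl]oxy}dimethylsilane (alkyne fragment, C7–C10 and C1) | C#CC[C@H](O[Si](C)(C)C(C)(C)C)COCc1ccc(OC)cc1 | intermediate
6 | 2-methyl-2-vinyl-1,3-dioxolane | C=CC1(C)OCCO1 | starting material
7 | rac-2-methyl-2-(oxiran-2-yl)-1,3-dioxolane (racemate) | CC1(C2CO2)OCCO1 | intermediate
8 | 2-methyl-2-[(S)-oxiran-2-yl]-1,3-dioxolane (epoxide fragment, C2–C4 and C15) | CC1([C@@H]2CO2)OCCO1 | intermediate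
9 | trimethylaluminium | C[Al](C)C | starting material
10 | dimethyl[(1E,4S)-4-(tert-butyldimethylsilyloxy)-5-(4-methoxybenzyloxy)-2-methylpent-1-en-1-yl]alane | C[Al](C)/C=C(\C)C[C@H](O[Si](C)(C)C(C)(C)C)COCc1ccc(OC)cc1 | intermediate (not isolated)
11 | lithium butyl(dimethyl)[(1E,4S)-4-(tert-butyldimethylsilyloxy)-5-(4-methoxybenzyloxy)-2-methylpent-1-en-1-yl]alanate | [Li+].CCCC[Al-](C)(C)/C=C(\C)C[C@H](O[Si](C)(C)C(C)(C)C)COCc1ccc(OC)cc1 | intermediate (not isolated)
12 | (1S,3E,6S)-6-(tert-butyldimethylsilyloxy)-7-(4-methoxybenzyloxy)-4-methyl-1-(2-methyl-1,3-dioxolan-2-yl)hept-3-en-1-ol (C3–C10 chain, 3S,8S) | COc1ccc(COC[C@@H](O[Si](C)(C)C(C)(C)C)C/C(C)=C/C[C@H](O)C2(C)OCCO2)cc1 | intermediate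
13 | (3S,5E,8S)-8-(tert-butyldimethylsilyloxy)-3-hydroxy-9-(4-methoxybenzyloxy)-6-methylnon-5-en-2-one | COc1ccc(COC[C@@H](O[Si](C)(C)C(C)(C)C)C/C(C)=C/C[C@H](O)C(C)=O)cc1 | intermediate
14 | ketenylidenetriphenylphosphorane, Ph3P=C=C=O | O=C=C=P(c1ccccc1)(c1ccccc1)c1ccccc1 | starting material
15 | (triphenylphosphoranylidene)acetate of the C3 hydroxyl of 13 | COc1ccc(COC[C@@H](O[Si](C)(C)C(C)(C)C)C/C(C)=C/C[C@H](OC(=O)C=P(c2ccccc2)(c2ccccc2)c2ccccc2)C(C)=O)cc1 | intermediate (not isolated)
16 | (S)-5-[(2E,5S)-5-(tert-butyldimethylsilyloxy)-6-(4-methoxybenzyloxy)-3-methylhex-2-en-1-yl]-4-methylfuran-2(5H)-one | COc1ccc(COC[C@@H](O[Si](C)(C)C(C)(C)C)C/C(C)=C/C[C@@H]2OC(=O)C=C2C)cc1 | intermediate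
17 | (2Z,4S,6E,9S)-9-(tert-butyldimethylsilyloxy)-10-(4-methoxybenzyloxy)-3,7-dimethyldeca-2,6-diene-1,4-diol | OC/C=C(/C)[C@@H](O)C/C=C(\C)C[C@H](O[Si](C)(C)C(C)(C)C)COCc1ccc(OC)cc1 | intermediate
18 | (2Z,4S,6E,9S)-1,9-bis(tert-butyldimethylsilyloxy)-10-(4-methoxybenzyloxy)-3,7-dimethyldeca-2,6-dien-4-ol | CC(C)(C)[Si](C)(C)OC/C=C(/C)[C@@H](O)C/C=C(\C)C[C@H](O[Si](C)(C)C(C)(C)C)COCc1ccc(OC)cc1 | intermediate (not isolated)
19 | (2Z,4S,6E,9S)-1,9-bis(tert-butyldimethylsilyloxy)-10-(4-methoxybenzyloxy)-3,7-dimethyldeca-2,6-dien-4-yl acetate | CC(C)(C)[Si](C)(C)OC/C=C(/C)[C@@H](OC(C)=O)C/C=C(\C)C[C@H](O[Si](C)(C)C(C)(C)C)COCc1ccc(OC)cc1 | intermediate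
20 | (2Z,4S,6E,9S)-1,9-bis(tert-butyldimethylsilyloxy)-10-hydroxy-3,7-dimethyldeca-2,6-dien-4-yl acetate | CC(C)(C)[Si](C)(C)OC/C=C(/C)[C@@H](OC(C)=O)C/C=C(\C)C[C@H](O[Si](C)(C)C(C)(C)C)CO | intermediate
21 | (2Z,4S,6E,9S)-1,9-bis(tert-butyldimethylsilyloxy)-3,7-dimethyl-10-oxodeca-2,6-dien-4-yl acetate | CC(C)(C)[Si](C)(C)OC/C=C(/C)[C@@H](OC(C)=O)C/C=C(\C)C[C@H](O[Si](C)(C)C(C)(C)C)C=O | intermediate
22 | methyl acrylate | C=CC(=O)OC | starting material
23 | methyl (4S,6E,9S,10Z)-9-acetoxy-4,12-bis(tert-butyldimethylsilyloxy)-3-hydroxy-6,10-dimethyl-2-methylidenedodeca-6,10-dienoate (C3 carbinol epimers) | CC(C)(C)[Si](C)(C)OC/C=C(/C)[C@@H](OC(C)=O)C/C=C(\C)C[C@H](O[Si](C)(C)C(C)(C)C)C(O)C(=C)C(=O)OC | intermediate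
24 | methyl (4S,6E,9S,10Z)-9-acetoxy-4-(tert-butyldimethylsilyloxy)-3,12-dihydroxy-6,10-dimethyl-2-methylidenedodeca-6,10-dienoate (C3 carbinol epimers) | OC/C=C(/C)[C@@H](OC(C)=O)C/C=C(\C)C[C@H](O[Si](C)(C)C(C)(C)C)C(O)C(=C)C(=O)OC | intermediate
25 | methyl (4S,6E,9S,10Z)-9-acetoxy-4-(tert-butyldimethylsilyloxy)-3-hydroxy-6,10-dimethyl-2-methylidene-12-oxododeca-6,10-dienoate (C3 carbinol epimers) | O=C/C=C(/C)[C@@H](OC(C)=O)C/C=C(\C)C[C@H](O[Si](C)(C)C(C)(C)C)C(O)C(=C)C(=O)OC | intermediate
26 | methyl (2Z,4S,6E,9S,10Z)-9-acetoxy-2-(bromomethyl)-4-(tert-butyldimethylsilyloxy)-6,10-dimethyl-12-oxododeca-2,6,10-trienoate | O=C/C=C(/C)[C@@H](OC(C)=O)C/C=C(\C)C[C@H](O[Si](C)(C)C(C)(C)C)/C=C(\CBr)C(=O)OC | intermediate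
27 | methyl (3S,6R,7S,8S)-3-acetoxy-8-(tert-butyldimethylsilyloxy)-6-hydroxygermacra-1(10)E,4Z,11(13)-trien-12-oate (formed as its chromium alkoxide) | C=C(C(=O)OC)[C@@H]1[C@@H](O[Si](C)(C)C(C)(C)C)C/C(C)=C/C[C@H](OC(C)=O)/C(C)=C\[C@H]1O | intermediate (not isolated)
28 | (3S,6R,7S,8S)-3-acetoxy-8-(tert-butyldimethylsilyloxy)germacra-1(10)E,4Z,11(13)-trien-6,12-olide | C=C1C(=O)O[C@@H]2/C=C(/C)[C@@H](OC(C)=O)C/C=C(\C)C[C@H](O[Si](C)(C)C(C)(C)C)[C@@H]12 | intermediate
29 | (3S,6R,7R,8S)-3-acetoxy-8-hydroxygermacra-1(10)E,4Z,11(13)-trien-6,12-olide | C=C1C(=O)O[C@@H]2/C=C(/C)[C@@H](OC(C)=O)C/C=C(\C)C[C@H](O)[C@@H]12 | intermediate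
30 | (3S,6R,7R,8S)-3-acetoxy-8-(3-methylbutanoyloxy)germacra-1(10)E,4Z,11(13)-trien-6,12-olide | C=C1C(=O)O[C@@H]2/C=C(/C)[C@@H](OC(C)=O)C/C=C(\C)C[C@H](OC(=O)CC(C)C)[C@@H]12 | intermediate
31 | (1R,3S,6R,7R,8S,10R)-3-acetoxy-1,10-epoxy-8-(3-methylbutanoyloxy)germacra-4Z,11(13)-dien-6,12-olide (CNP0157657.1) | C=C1C(=O)O[C@@H]2/C=C(/C)[C@@H](OC(C)=O)C[C@H]3O[C@]3(C)C[C@H](OC(=O)CC(C)C)[C@@H]12 | target

## Count and risks

Total step count: 20. Longest linear sequence: 18 steps (steps 1–3 and 6–20, from 1); the epoxide branch (steps 4 and 5) joins at step 6.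

Least certain steps:

**Step 6 (key step).** What may go wrong: alanate 11 is only a moderate nucleophile, and C2 of epoxide 8 sits next to a carbon attached to a quaternary ketal centre. The opening may therefore be slow and lose to transfer of butyl or methyl from aluminium, or to Lewis-acid-induced rearrangement of the epoxide by residual aluminium species. Fallback (sets out from 5, returns at 12): the same zirconium-catalysed methylalumination is run, but alane 10 is quenched with iodine to give the (E)-vinyl iodide F1. Iodine–lithium exchange with t-BuLi in Et2O at −78 °C gives the alkenyllithium F2, which opens 8 at C2 in the presence of BF3·OEt2 at −78 °C to give 12. The same two bonds are formed, in two operations with a stronger nucleophile–electrophile pair.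

**Step 17.** What may go wrong: intermolecular coupling may compete with closure of the strained ring, and the face selection at C6 and C7 rests on a transition-state model for a ring whose conformation is not known. The closure may favour the cis-fused lactone or the C7 epimer, and neither can be corrected afterwards. Fallback (sets out from 26, returns at 28; no new compound, F0): substrate control is replaced by reagent control. The closure is run as a catalytic, ligand-controlled chromium allylation with CrCl2 in catalytic amount, a chiral oxazoline–sulfonamide ligand, Mn powder as terminal reductant and Cp2ZrCl2 for turnover. The ligand then chooses the C6 face, and the enantiomer that matches the bias of the C8 centre can be selected.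

**Step 20.** What may go wrong: the peracid may attack the wrong face of C1=C10 if the reactive ring conformer is not the one assumed, and the acid formed may trigger transannular opening of the epoxide onto C4=C5. Fallback (sets out from 30, returns at 31): NBS in aqueous THF adds bromine to the same accessible face and water anti at C10, giving bromohydrin F3. K2CO3 in acetone then closes O10 onto C1 with inversion, which puts the epoxide on the face opposite to the one a peracid attacks.

**Step 13.** What may go wrong: the hindered α-silyloxy aldehyde may react only over days, during which the amine can epimerise C8 by enolisation. Fallback (sets out from 21, returns at 23): methyl propiolate is hydroaluminated with i-Bu2AlH and N-methylmorpholine N-oxide in THF to give [1-(methoxycarbonyl)vinyl]diisobutylalane F4, which adds to 21 at 0 °C. This is an organometallic addition with no amine base.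

**Step 8.** What may go wrong: addition of the hindered secondary hydroxyl to the ketene ylide needs heat, under which acyloin 13 can tautomerise through its enediol and lose the C3 configuration. Fallback (sets out from 13, returns at 16): the hydroxyl is esterified at rt with diethylphosphonoacetic acid (DCC, DMAP) to give phosphonoacetate F5, and an intramolecular Horner–Wadsworth–Emmons reaction under Masamune–Roush conditions (LiCl, i-Pr2NEt, MeCN, rt) closes the butenolide 16.

## Further compounds

F1 | step 6 | (S,E)-tert-butyl{[5-iodo-1-(4-methoxybenzyloxy)-4-methylpent-4-en-2-yl]oxy}dimethylsilane | I/C=C(\C)C[C@H](O[Si](C)(C)C(C)(C)C)COCc1ccc(OC)cc1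
F2 | step 6 | [(1E,4S)-4-(tert-butyldimethylsilyloxy)-5-(4-methoxybenzyloxy)-2-methylpent-1-en-1-yl]lithium | [Li]/C=C(\C)C[C@H](O[Si](C)(C)C(C)(C)C)COCc1ccc(OC)cc1
F0 | step 17 | none | none
F3 | step 20 | 1-bromo-10-hydroxy bromohydrin of 30 (bromine at C1 on the face opposite to the epoxide oxygen of 31, hydroxyl at C10 as in 31) | C=C1C(=O)O[C@@H]2/C=C(/C)[C@@H](OC(C)=O)C[C@H](Br)[C@](C)(O)C[C@H](OC(=O)CC(C)C)[C@@H]12
F4 | step 13 | [1-(methoxycarbonyl)vinyl]diisobutylalane | C=C([Al](CC(C)C)CC(C)C)C(=O)OC
F5 | step 8 | (diethoxyphosphoryl)acetate of the C3 hydroxyl of 13 | COc1ccc(COC[C@@H](O[Si](C)(C)C(C)(C)C)C/C(C)=C/C[C@H](OC(=O)CP(=O)(OCC)OCC)C(C)=O)cc1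
A1 | alternative 1 | 3-(bromomethyl)butenolide with the C8 aldehyde (7,8-seco precursor, C3 acetate) | O=CC/C(C)=C/C[C@H](OC(C)=O)/C(C)=C\[C@H]1OC(=O)C(CBr)=C1
A2 | alternative 1 | 3-acetoxy-8-hydroxygermacra-1(10)E,4Z,11(13)-trien-6,12-olide (identical with 29) | C=C1C(=O)O[C@@H]2/C=C(/C)[C@@H](OC(C)=O)C/C=C(\C)C[C@H](O)[C@@H]12
A3 | alternative 2 | cis-anti-cis tricyclic photoadduct with the bicyclo[2.2.0]hexane core (C1–C4 and C5–C10 bonds, C6 ketone, C8 silyl ether) | O=C1[C@H]2[C@]3(C)CC[C@@H]3[C@@]2(C)C[C@H](O[Si](C)(C)C(C)(C)C)C1
A4 | alternative 2 | (2Z,6E)-3,7-dimethyl-9-(tert-butyldimethylsilyloxy)cyclodeca-2,6-dienone | O=C1/C=C(/C)CC/C=C(\C)C[C@H](O[Si](C)(C)C(C)(C)C)C1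
A5 | alternative 3 | γ-butyrolactone with the C1 aldehyde and the C10 methyl ketone (1,10-seco precursor, C3 triethylsilyl ether, C8 TBS ether) | O=CC[C@H](O[Si](CC)(CC)CC)/C(C)=C\[C@H]1OC(=O)C[C@@H]1[C@@H](O[Si](C)(C)C(C)(C)C)CC(C)=O
A6 | alternative 3 | ten-membered 1,10-diol lactone | O=C1O[C@@H]2/C=C(/C)[C@@H](O[Si](CC)(CC)CC)C[C@H](O)[C@](C)(O)C[C@H](O[Si](C)(C)C(C)(C)C)[C@H]2C1
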